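**Retrosynthetic overview**
- The tetronic acid is the only ring formed and it is closed last, through its two C–O bonds: enantioselective γ-oxygenation of an acyclic β-keto ester dianion (C5–O, sets 5R), then lactonisation (O1–C2).
- The β-keto ester comes from γ-alkylation of the methyl 2-methylacetoacetate dianion with an (E,E,E)-trienyl allylic chloride.
- The chloride comes from Julia–Kocienski olefination of 8-chlorogeranial (geranyl acetate: SeO2, chlorination, deacetylation, MnO2) with an (S)-configured phenyltetrazolyl sulfone.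
- The sulfone comes from Evans allylation (sets 10S), reduction, Mitsunobu thioetherification, oxidation and B-alkyl Suzuki coupling; the furan ring is bought as 3-bromofuran.

Assumption: the SMILES is read as (5R) at the lactone carbon, (10S) in the side chain and E at all three chain alkenes; the sense of induction in step 12 is taken from the reported behaviour of the oxaziridine with Z-configured ketone enolates, not from an experiment on this substrate.

**Step 1**
Reactants: 1 (R)-4-benzyl-3-propanoyloxazolidin-2-one; 2 allyl iodide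
Product: 4 (R)-4-benzyl-3-[(2S)-2-methylpent-4-enoyl]oxazolidin-2-one, via sodium enolate 3 (not isolated)
Conditions: NaN(SiMe3)2, THF, −78 °C; then allyl iodide, −78 → −45 °C
Reagents that add atoms: allyl iodide (2), C=CCI
Why: Evans asymmetric alkylation: the chelated Z-configured sodium enolate is allylated on the face opposite the benzyl group of the (R)-auxiliary, which sets the (S)-methyl stereocentre that becomes C10 of the side chain (dr ≥ 95:5 expected).

**Step 2**
Reactants: 4 (R)-4-benzyl-3-[(2S)-2-methylpent-4-enoyl]oxazolidin-2-one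
Product: 5 (S)-2-methylpent-4-en-1-ol
Conditions: LiBH4, H2O (1 equiv), Et2O, 0 °C
Reagents that add atoms: none
Why: Reductive cleavage of the N-acyl oxazolidinone at the exocyclic carbonyl gives the primary alcohol without touching the α-stereocentre or the alkene and returns the auxiliary.

**Step 3**
Reactants: 5 (S)-2-methylpent-4-en-1-ol; 6 1-phenyl-1H-tetrazole-5-thiol
Product: 7 5-{[(2S)-2-methylpent-4-en-1-yl]sulfanyl}-1-phenyl-1H-tetrazole
Conditions: PPh3, DIAD, THF, 0 °C → rt
Reagents that add atoms: 1-phenyl-1H-tetrazole-5-thiol (6), Sc1nnnn1-c1ccccc1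
Why: Mitsunobu thioetherification: the acidic thiol displaces the activated primary alcohol by SN2 at a CH2 carbon, so the neighbouring stereocentre is untouched.

**Step 4**
Reactants: 7 5-{[(2S)-2-methylpent-4-en-1-yl]sulfanyl}-1-phenyl-1H-tetrazole
Product: 8 5-{[(2S)-2-methylpent-4-en-1-yl]sulfonyl}-1-phenyl-1H-tetrazole
Conditions: (NH4)6Mo7O24·4H2O (10 mol %), 30 % H2O2, EtOH, 0 °C → rt
Reagents that add atoms: hydrogen peroxide, OO
Why: Molybdate-catalysed peroxide oxidation of sulfide to sulfone; the electrophilic peroxo species oxidises sulfur far faster than an unactivated terminal alkene, and the furan is not yet present.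

**Step 5**
Reactants: 8 5-{[(2S)-2-methylpent-4-en-1-yl]sulfonyl}-1-phenyl-1H-tetrazole; 9 3-bromofuran
Product: 11 5-{[(2S)-5-(furan-3-yl)-2-methylpentyl]sulfonyl}-1-phenyl-1H-tetrazole, via B-alkyl-9-BBN borane 10 (not isolated)
Conditions: 9-BBN, THF, 0 °C → rt; then 3-bromofuran, PdCl2(dppf) (5 mol %), aq. K3PO4, DMF, rt
Reagents that add atoms: 3-bromofuran (9), Brc1ccoc1
Why: Anti-Markovnikov hydroboration of the terminal alkene followed by B-alkyl Suzuki–Miyaura coupling forms the sp3–sp2 bond at furan C3; the remote stereocentre is not involved.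

**Step 6**
Reactants: 12 geranyl acetate
Product: 13 (2E,6E)-8-hydroxy-3,7-dimethylocta-2,6-dien-1-yl acetate
Conditions: SeO2 (0.4 equiv), t-BuOOH, salicylic acid (cat.), CH2Cl2, rt
Reagents that add atoms: tert-butyl hydroperoxide, CC(C)(C)OO (terminal oxygen source, delivered through catalytic SeO2, O=[Se]=O)
Why: Sharpless–Umbreit allylic oxidation (ene reaction, then [2,3]-sigmatropic shift) hydroxylates the E-methyl group of the more electron-rich 6,7-alkene, the 2,3-alkene being deactivated by the allylic acetate.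

**Step 7**
Reactants: 13 (2E,6E)-8-hydroxy-3,7-dimethylocta-2,6-dien-1-yl acetate
Product: 15 (2E,6E)-8-chloro-3,7-dimethylocta-2,6-dien-1-yl acetate, via allylic mesylate 14 (not isolated)
Conditions: MsCl, 2,4,6-collidine, LiCl, DMF, 0 °C
Reagents that add atoms: lithium chloride, [Li+].[Cl-]
Why: Collington–Meyers allylic chlorination: mesylation then SN2 displacement by chloride converts the primary allylic alcohol into the chloride without allylic transposition or loss of E geometry.

**Step 8**
Reactants: 15 (2E,6E)-8-chloro-3,7-dimethylocta-2,6-dien-1-yl acetate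
Product: 16 (2E,6E)-8-chloro-3,7-dimethylocta-2,6-dien-1-ol
Conditions: K2CO3 (0.5 equiv), MeOH, 0 °C
Reagents that add atoms: none
Why: Carbonate-catalysed transesterification removes the acetate; the primary allylic chloride is not solvolysed by dilute methanolic carbonate at 0 °C within the reaction time.

**Step 9**
Reactants: 16 (2E,6E)-8-chloro-3,7-dimethylocta-2,6-dien-1-ol
Product: 17 (2E,6E)-8-chloro-3,7-dimethylocta-2,6-dienal
Conditions: MnO2, CH2Cl2, rt
Reagents that add atoms: none
Why: MnO2 oxidation, selective for allylic alcohols, gives the enal without E/Z isomerisation, over-oxidation or attack on the C–Cl bond.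

**Step 10**
Reactants: 11 5-{[(2S)-5-(furan-3-yl)-2-methylpentyl]sulfonyl}-1-phenyl-1H-tetrazole; 17 (2E,6E)-8-chloro-3,7-dimethylocta-2,6-dienal
Product: 19 3-[(4S,5E,7E,11E)-13-chloro-4,8,12-trimethyltrideca-5,7,11-trien-1-yl]furan, via potassium sulfonyl carbanion 18 (not isolated)
Conditions: KN(SiMe3)2, DME, −60 °C; then 17, −60 °C → rt
Reagents that add atoms: none
Why: Julia–Kocienski olefination: at −60 °C the sulfonyl carbanion adds to the aldehyde much faster than it displaces the allylic chloride, and Smiles rearrangement with loss of SO2 and the tetrazololate gives the E-alkene of the conjugated diene (E favoured with potassium in DME); the stereocentre next to the carbanion carries no acidic hydrogen and is not epimerised.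

**Step 11**
Reactants: 19 3-[(4S,5E,7E,11E)-13-chloro-4,8,12-trimethyltrideca-5,7,11-trien-1-yl]furan; 20 methyl 2-methyl-3-oxobutanoate
Product: 22 methyl (2RS,6E,10E,12E,14S)-17-(furan-3-yl)-2,6,10,14-tetramethyl-3-oxoheptadeca-6,10,12-trienoate, via dilithium dianion 21 (not isolated)
Conditions: LiN(iPr)2 (2 equiv per 20), THF, 0 °C; then 19, 0 °C → rt; 1 M HCl quench
Reagents that add atoms: methyl 2-methyl-3-oxobutanoate (20), COC(=O)C(C)C(C)=O
Why: Huckin–Weiler dianion alkylation: the γ-carbanion, the more nucleophilic site of the dianion, displaces the primary allylic chloride by SN2 without transposition; the C2 epimer mixture is inconsequential because C2 becomes sp2 in step 12.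

**Step 12**
Reactants: 22 methyl (2RS,6E,10E,12E,14S)-17-(furan-3-yl)-2,6,10,14-tetramethyl-3-oxoheptadeca-6,10,12-trienoate
Product: 25 (5R)-5-[(2E,6E,8E,10S)-13-(furan-3-yl)-2,6,10-trimethyltrideca-2,6,8-trien-1-yl]-4-hydroxy-3-methylfuran-2(5H)-one, via dilithium dianion 23 (not isolated), via γ-hydroxy β-keto ester dilithium salt 24 (not isolated)
Conditions: LiN(iPr)2 (2.2 equiv), THF, −78 → 0 °C; (1R)-(−)-(10-camphorsulfonyl)oxaziridine (1.05 equiv), −78 °C; then MeOH, −78 °C → rt; cold 0.5 M HCl
Reagents that add atoms: (1R)-(−)-(10-camphorsulfonyl)oxaziridine, CC1(C)[C@H]2CC[C@@]13CS(=O)(=O)N4O[C@]34C2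
Why: Proposed new method: reagent-controlled enantioselective γ-hydroxylation of a β-keto ester dianion with in situ lactonisation, which forms the C5–O bond, sets (5R) and closes the tetronic acid ring in one flask; the dianion reacts with electrophiles only at its γ-carbon (Weiler regiochemistry), that terminus is a Z-configured enolate because the substituted enolate unit on the carbonyl carbon plays the role of an aryl group, and Z-ketone enolates are oxygenated by the sterically biased oxaziridine through an open SN2-type transition state at oxygen with the (+)-reagent giving (S)-carbinols, so the (−)-reagent is used for (R); the hemiaminal collapses to the sulfonimine and a γ-alkoxide, which after MeOH is added attacks the ester (5-exo-trig) and expels methoxide to give the tetronate (pKa about 4, the thermodynamic sink), and C5 is then flanked only by an enolate and cannot epimerise; the remote (10S) centre plays no part; closest known reaction types are the Davis asymmetric hydroxylation of ketone mono-enolates with (camphorsulfonyl)oxaziridines, the Weiler γ-functionalisation of β-keto ester dianions and the base-mediated lactonisation of γ-hydroxy β-keto esters.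

**Compound list**
1 | (R)-4-benzyl-3-propanoyloxazolidin-2-one | CCC(=O)N1[C@H](Cc2ccccc2)COC1=O | starting material
2 | allyl iodide | C=CCI | starting material
3 | sodium Z-enolate of 1 (not isolated) | [Na+].C/C=C(\[O-])N1[C@H](Cc2ccccc2)COC1=O | intermediate
4 | (R)-4-benzyl-3-[(2S)-2-methylpent-4-enoyl]oxazolidin-2-one | C=CC[C@H](C)C(=O)N1[C@H](Cc2ccccc2)COC1=O | intermediate
5 | (S)-2-methylpent-4-en-1-ol | C=CC[C@H](C)CO | intermediate
6 | 1-phenyl-1H-tetrazole-5-thiol | Sc1nnnn1-c1ccccc1 | starting material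
7 | 5-{[(2S)-2-methylpent-4-en-1-yl]sulfanyl}-1-phenyl-1H-tetrazole | C=CC[C@H](C)CSc1nnnn1-c1ccccc1 | intermediate
8 | 5-{[(2S)-2-methylpent-4-en-1-yl]sulfonyl}-1-phenyl-1H-tetrazole | C=CC[C@H](C)CS(=O)(=O)c1nnnn1-c1ccccc1 | intermediate
9 | 3-bromofuran | Brc1ccoc1 | starting material
10 | 5-{[(2S)-5-(9-borabicyclo[3.3.1]nonan-9-yl)-2-methylpentyl]sulfonyl}-1-phenyl-1H-tetrazole (not isolated) | B1(CCC[C@H](C)CS(=O)(=O)c2nnnn2-c2ccccc2)C2CCCC1CCC2 | intermediate
11 | 5-{[(2S)-5-(furan-3-yl)-2-methylpentyl]sulfonyl}-1-phenyl-1H-tetrazole | c1cc(CCC[C@H](C)CS(=O)(=O)c2nnnn2-c2ccccc2)co1 | intermediate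
12 | geranyl acetate, (2E)-3,7-dimethylocta-2,6-dien-1-yl acetate | CC(C)=CCC/C(C)=C/COC(C)=O | starting material
13 | (2E,6E)-8-hydroxy-3,7-dimethylocta-2,6-dien-1-yl acetate | OC/C(C)=C/CC/C(C)=C/COC(C)=O | intermediate
14 | (2E,6E)-8-acetoxy-2,6-dimethylocta-2,6-dien-1-yl methanesulfonate (not isolated) | CS(=O)(=O)OC/C(C)=C/CC/C(C)=C/COC(C)=O | intermediate
15 | (2E,6E)-8-chloro-3,7-dimethylocta-2,6-dien-1-yl acetate | ClC/C(C)=C/CC/C(C)=C/COC(C)=O | intermediate
16 | (2E,6E)-8-chloro-3,7-dimethylocta-2,6-dien-1-ol | ClC/C(C)=C/CC/C(C)=C/CO | intermediate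
17 | (2E,6E)-8-chloro-3,7-dimethylocta-2,6-dienal | ClC/C(C)=C/CC/C(C)=C/C=O | intermediate
18 | potassium α-sulfonyl carbanion of 11 (not isolated) | [K+].c1cc(CCC[C@H](C)[CH-]S(=O)(=O)c2nnnn2-c2ccccc2)co1 | intermediate
19 | 3-[(4S,5E,7E,11E)-13-chloro-4,8,12-trimethyltrideca-5,7,11-trien-1-yl]furan | ClC/C(C)=C/CC/C(C)=C/C=C/[C@@H](C)CCCc1ccoc1 | intermediate
20 | methyl 2-methyl-3-oxobutanoate | COC(=O)C(C)C(C)=O | starting material
21 | dilithium dianion of 20 (not isolated) | [Li+].[Li+].COC(=O)[C-](C)C(=O)[CH2-] | intermediate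
22 | methyl (2RS,6E,10E,12E,14S)-17-(furan-3-yl)-2,6,10,14-tetramethyl-3-oxoheptadeca-6,10,12-trienoate (C2 epimer mixture) | COC(=O)C(C)C(=O)CC/C(C)=C/CC/C(C)=C/C=C/[C@@H](C)CCCc1ccoc1 | intermediate
23 | dilithium dianion of 22 (not isolated) | [Li+].[Li+].COC(=O)[C-](C)C(=O)[CH-]C/C(C)=C/CC/C(C)=C/C=C/[C@@H](C)CCCc1ccoc1 | intermediate
24 | dilithium salt of methyl (4R,6E,10E,12E,14S)-17-(furan-3-yl)-4-hydroxy-2,6,10,14-tetramethyl-3-oxoheptadeca-6,10,12-trienoate (not isolated) | [Li+].[Li+].COC(=O)[C-](C)C(=O)[C@H]([O-])C/C(C)=C/CC/C(C)=C/C=C/[C@@H](C)CCCc1ccoc1 | intermediate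
25 | (5R)-5-[(2E,6E,8E,10S)-13-(furan-3-yl)-2,6,10-trimethyltrideca-2,6,8-trien-1-yl]-4-hydroxy-3-methylfuran-2(5H)-one | CC1=C(O)[C@@H](C/C(C)=C/CC/C(C)=C/C=C/[C@@H](C)CCCc2ccoc2)OC1=O | target

**Step count**
Total: 12 steps. Longest linear sequence: 8 steps (steps 1–5, then 10, 11, 12); the geranyl branch (steps 6–9) is 4 steps before the union.

**Three steps most likely to fail**

Step 12 (the proposed new method). The risks are the level and sense of induction with a lithium dianion, a second hydroxylation at C2 by excess reagent, and incomplete lactonisation. The sense must be confirmed on the first run; the antipodal oxaziridine is equally available. The fallback uses known chemistry, sets out from 19 and returns at 25. Alkylation of dilithioacetate (AcOH, 2 LiN(iPr)2, THF/DMPU) with 19 gives (4E,8E,10E,12S)-15-(furan-3-yl)-4,8,12-trimethylpentadeca-4,8,10-trienoic acid F1. Pivaloyl chloride/Et3N, then (R)-4-benzyloxazolidin-2-one and LiCl, gives (R)-4-benzyl-3-[(4E,8E,10E,12S)-15-(furan-3-yl)-4,8,12-trimethylpentadeca-4,8,10-trienoyl]oxazolidin-2-one F2. Evans hydroxylation of its sodium enolate (NaN(SiMe3)2, THF, −78 °C, racemic trans-3-phenyl-2-(phenylsulfonyl)oxaziridine), with oxygen delivered anti to the benzyl group, gives (R)-4-benzyl-3-[(2R,4E,8E,10E,12S)-15-(furan-3-yl)-2-hydroxy-4,8,12-trimethylpentadeca-4,8,10-trienoyl]oxazolidin-2-one F3. CH3OMgBr in MeOH at 0 °C releases methyl (2R,4E,8E,10E,12S)-15-(furan-3-yl)-2-hydroxy-4,8,12-trimethylpentadeca-4,8,10-trienoate F4. Propanoic anhydride/DMAP gives methyl (2R,4E,8E,10E,12S)-15-(furan-3-yl)-4,8,12-trimethyl-2-(propanoyloxy)pentadeca-4,8,10-trienoate F5. Dieckmann cyclisation with LiN(SiMe3)2 (THF, −78 → 0 °C) closes the tetronic acid 25 with the C5 configuration retained.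

Step 10 (Julia–Kocienski olefination beside an allylic chloride). The risks are alkylation of the sulfonyl carbanion by the chloride and an E/Z mixture at the new alkene. The fallback consumes the chloride before the sulfone is introduced; it sets out from 16 and returns at 22. Dianion 21 (3 equiv, the first equivalent being spent on the hydroxyl) alkylates 16 to give methyl (2RS,6E,10E)-12-hydroxy-2,6,10-trimethyl-3-oxododeca-6,10-dienoate F6. MnO2 oxidation gives methyl (2RS,6E,10E)-2,6,10-trimethyl-3,12-dioxododeca-6,10-dienoate F7. Its acidic β-keto ester is masked by KN(SiMe3)2 (1 equiv, −78 °C) as the potassium enolate of the keto aldehyde F8 (not isolated), which is added to carbanion 18 in DME at −60 °C; acidic work-up gives 22.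

Step 5 (B-alkyl Suzuki coupling in the presence of the base-sensitive tetrazolyl sulfone). The risks are attack of aqueous base on the sulfone and slow coupling of the electron-rich bromofuran. The fallback makes the C–C bond before the sulfone exists; it sets out from 7 and returns at 11. Hydroboration of sulfide 7 with 9-BBN gives 5-{[(2S)-5-(9-borabicyclo[3.3.1]nonan-9-yl)-2-methylpentyl]sulfanyl}-1-phenyl-1H-tetrazole F9 (not isolated). Coupling with 9 (PdCl2(dppf), aq. K3PO4, DMF) gives 5-{[(2S)-5-(furan-3-yl)-2-methylpentyl]sulfanyl}-1-phenyl-1H-tetrazole F10. Oxidation with (NH4)6Mo7O24·4H2O/H2O2 in neutral EtOH at 0 °C, monitored closely because the furan is now present, gives 11.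

**Further compounds**
F1 | step 12 | (4E,8E,10E,12S)-15-(furan-3-yl)-4,8,12-trimethylpentadeca-4,8,10-trienoic acid | OC(=O)CC/C(C)=C/CC/C(C)=C/C=C/[C@@H](C)CCCc1ccoc1
F2 | step 12 | (R)-4-benzyl-3-[(4E,8E,10E,12S)-15-(furan-3-yl)-4,8,12-trimethylpentadeca-4,8,10-trienoyl]oxazolidin-2-one | O=C(CC/C(C)=C/CC/C(C)=C/C=C/[C@@H](C)CCCc1ccoc1)N1[C@H](Cc2ccccc2)COC1=O
F3 | step 12 | (R)-4-benzyl-3-[(2R,4E,8E,10E,12S)-15-(furan-3-yl)-2-hydroxy-4,8,12-trimethylpentadeca-4,8,10-trienoyl]oxazolidin-2-one | O=C([C@H](O)C/C(C)=C/CC/C(C)=C/C=C/[C@@H](C)CCCc1ccoc1)N1[C@H](Cc2ccccc2)COC1=O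
F4 | step 12 | methyl (2R,4E,8E,10E,12S)-15-(furan-3-yl)-2-hydroxy-4,8,12-trimethylpentadeca-4,8,10-trienoate | COC(=O)[C@H](O)C/C(C)=C/CC/C(C)=C/C=C/[C@@H](C)CCCc1ccoc1
F5 | step 12 | methyl (2R,4E,8E,10E,12S)-15-(furan-3-yl)-4,8,12-trimethyl-2-(propanoyloxy)pentadeca-4,8,10-trienoate | CCC(=O)O[C@H](C/C(C)=C/CC/C(C)=C/C=C/[C@@H](C)CCCc1ccoc1)C(=O)OC
F6 | step 10 | methyl (2RS,6E,10E)-12-hydroxy-2,6,10-trimethyl-3-oxododeca-6,10-dienoate | COC(=O)C(C)C(=O)CC/C(C)=C/CC/C(C)=C/CO
F7 | step 10 | methyl (2RS,6E,10E)-2,6,10-trimethyl-3,12-dioxododeca-6,10-dienoate | COC(=O)C(C)C(=O)CC/C(C)=C/CC/C(C)=C/C=O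
F8 | step 10 | potassium enolate of F7 (not isolated) | [K+].COC(=O)[C-](C)C(=O)CC/C(C)=C/CC/C(C)=C/C=O
F9 | step 5 | 5-{[(2S)-5-(9-borabicyclo[3.3.1]nonan-9-yl)-2-methylpentyl]sulfanyl}-1-phenyl-1H-tetrazole (not isolated) | B1(CCC[C@H](C)CSc2nnnn2-c2ccccc2)C2CCCC1CCC2
F10 | step 5 | 5-{[(2S)-5-(furan-3-yl)-2-methylpentyl]sulfanyl}-1-phenyl-1H-tetrazole | c1cc(CCC[C@H](C)CSc2nnnn2-c2ccccc2)co1
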